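**Retrosynthetic overview**
1. Target 16 ⇐ enone 13 by a catalyst-controlled (CBS) 1,2-reduction; this sets the only stereocentre (R) in the last step.
2. 13 ⇐ o-quinone methide 11 (ring-A benzylic carbon, electrophile) + Breslow enaminol 12 of methacrolein 9 (acyl-anion equivalent). This is the key ArCH2–C(=O) bond, joining two normally electrophilic carbons on the unprotected dimer 8.
3. 8 ⇐ o-quinone methide 7 (from ring-B ketone 5 via its Mannich base) + phlorisobutyrophenone 3 (methylene bridge).
4. 3 ⇐ phloroglucinol 1 + isobutyryl chloride 2; 5 ⇐ nuclear C-methylation of 4.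
5. No ring is constructed: both benzene rings are bought (1 and 4). Order of events: ring decoration, bridge, side chain, stereocentre.

Assumption: 4, Eschenmoser's salt and the thiazolium salt are taken as inexpensive catalogue chemicals, and a one-pot sequence ending in one isolated product is counted as one step.

**Step 1**
Reactants: 1 phloroglucinol; 2 isobutyryl chloride
Product: 3 2-methyl-1-(2,4,6-trihydroxyphenyl)propan-1-one (phlorisobutyrophenone)
Conditions: AlCl3 (3.5 equiv), PhNO2/CH2Cl2, 0 °C → 40 °C; then ice/aq. HCl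
Reagents that add atoms: none
Why: Friedel–Crafts acylation of the strongly activated phloroglucinol, in which the AlCl3-complexed ketone deactivates the ring so that mono-C-acylation predominates.

**Step 2**
Reactants: 4 1-(2,6-dihydroxy-4-methoxyphenyl)ethan-1-one
Product: 5 1-(2,6-dihydroxy-4-methoxy-3-methylphenyl)ethan-1-one
Conditions: NaOMe (1.1 equiv), MeI (1.05 equiv), MeOH, 0 °C → rt
Reagents that add atoms: iodomethane CI
Why: Nuclear C-methylation of the ambident, enolate-like acylphloroglucinol anion (C-alkylation of a phenoxide in protic medium); the two free ring positions are equivalent and one equivalent of MeI limits over-methylation.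

**Step 3**
Reactants: 5 1-(2,6-dihydroxy-4-methoxy-3-methylphenyl)ethan-1-one; 3 phlorisobutyrophenone
Product: 8 1-{3-[(3-acetyl-2,4-dihydroxy-6-methoxy-5-methylphenyl)methyl]-2,4,6-trihydroxyphenyl}-2-methylpropan-1-one, via Mannich base 6 (not isolated), via o-quinone methide 7 (not isolated)
Conditions: Eschenmoser's salt (1.0 equiv), Et3N (1.1 equiv), MeCN, 0 °C → rt; then 3 (3 equiv), 80 °C
Reagents that add atoms: Eschenmoser's salt (N,N-dimethylmethyleneiminium iodide) C=[N+](C)C.[I-]
Why: Mannich aminomethylation at the only free ring carbon of 5, thermal loss of dimethylamine to o-quinone methide 7, and Friedel–Crafts-type Michael capture by a ring carbon of 3 (threefold excess suppresses double bridging) give the methylene bridge.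

**Step 4**
Reactants: 8 methylene-bridged dimer; 9 methacrolein
Product: 13 1-{3-[(3-acetyl-2,4-dihydroxy-6-methoxy-5-methylphenyl)methyl]-2,4,6-trihydroxy-5-(2-methylpropanoyl)phenyl}-3-methylbut-3-en-2-one, via Mannich base 10 (not isolated), via o-quinone methide 11 (not isolated), via Breslow enaminol 12 (not isolated)
Conditions: Eschenmoser's salt (1.0 equiv), Et3N (1.1 equiv), DMF, 0 °C → rt; then 9 (5 equiv, slow addition), 3-benzyl-5-(2-hydroxyethyl)-4-methylthiazolium chloride (20 mol%), Et3N (2 equiv), 70 °C, N2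
Reagents that add atoms: Eschenmoser's salt (N,N-dimethylmethyleneiminium iodide) C=[N+](C)C.[I-]
Why: Proposed new method: aminomethylation at the last free ring carbon and loss of dimethylamine give o-quinone methide 11 with an electrophilic benzylic carbon, while the thiazol-2-ylidene turns the carbonyl carbon of 9 into the nucleophilic carbon of Breslow enaminol 12, and 1,4-addition with rearomatisation and release of the carbene forms ArCH2–C(=O) from two normally electrophilic carbons; the thiazolium catalyst and the α-methyl group should favour acyl-anion over homoenolate reactivity; the closest known chemistry is the Stetter reaction of aldehydes with Mannich bases as in situ Michael acceptors and NHC-mediated acylation of quinone methides.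

**Step 5**
Reactants: 13 side-chain enone
Product: 16 1-{3-[(3-acetyl-2,4-dihydroxy-6-methoxy-5-methylphenyl)methyl]-2,4,6-trihydroxy-5-[(2R)-2-hydroxy-3-methylbut-3-en-1-yl]phenyl}-2-methylpropan-1-one, via pentakis-TMS ketone 14 (not isolated), via pentakis-TMS carbinol 15 (not isolated)
Conditions: HMDS, cat. TMSCl, MeCN, 60 °C, evaporate; (S)-Me-CBS (20 mol%), catecholborane (2 equiv), toluene, −78 °C; MeOH, then citric acid, rt
Reagents that add atoms: none
Why: Corey–Bakshi–Shibata reduction in which transient silylation masks the phenols and leaves the two di-ortho-substituted aryl ketones too hindered to react, the (S)-oxazaborolidine binds the enone with isopropenyl as the large group and delivers hydride 1,2 to give the (R)-allylic alcohol (same sense as acetophenone → (R)-1-phenylethanol), and mild methanolysis removes the aryl TMS ethers.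

**Compound list**
1 | phloroglucinol (benzene-1,3,5-triol) | Oc1cc(O)cc(O)c1 | starting material
2 | isobutyryl chloride (2-methylpropanoyl chloride) | CC(C)C(=O)Cl | starting material
3 | 2-methyl-1-(2,4,6-trihydroxyphenyl)propan-1-one | CC(C)C(=O)c1c(O)cc(O)cc1O | intermediate
4 | 1-(2,6-dihydroxy-4-methoxyphenyl)ethan-1-one | CC(=O)c1c(O)cc(OC)cc1O | starting material
5 | 1-(2,6-dihydroxy-4-methoxy-3-methylphenyl)ethan-1-one | CC(=O)c1c(O)c(C)c(OC)cc1O | intermediate
6 | 1-{3-[(dimethylamino)methyl]-2,6-dihydroxy-4-methoxy-5-methylphenyl}ethan-1-one | CC(=O)c1c(O)c(C)c(OC)c(CN(C)C)c1O | intermediate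
7 | 2-acetyl-3-hydroxy-5-methoxy-4-methyl-6-methylidenecyclohexa-2,4-dien-1-one | C=C1C(=O)C(C(C)=O)=C(O)C(C)=C1OC | intermediate
8 | 1-{3-[(3-acetyl-2,4-dihydroxy-6-methoxy-5-methylphenyl)methyl]-2,4,6-trihydroxyphenyl}-2-methylpropan-1-one | CC(C)C(=O)c1c(O)cc(O)c(Cc2c(O)c(C(C)=O)c(O)c(C)c2OC)c1O | intermediate
9 | methacrolein (2-methylprop-2-enal) | C=C(C)C=O | starting material
10 | 1-{3-[(3-acetyl-2,4-dihydroxy-6-methoxy-5-methylphenyl)methyl]-5-[(dimethylamino)methyl]-2,4,6-trihydroxyphenyl}-2-methylpropan-1-one | CC(C)C(=O)c1c(O)c(CN(C)C)c(O)c(Cc2c(O)c(C(C)=O)c(O)c(C)c2OC)c1O | intermediate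
11 | 2-[(3-acetyl-2,4-dihydroxy-6-methoxy-5-methylphenyl)methyl]-3,5-dihydroxy-6-methylidene-4-(2-methylpropanoyl)cyclohexa-2,4-dien-1-one | C=C1C(=O)C(Cc2c(O)c(C(C)=O)c(O)c(C)c2OC)=C(O)C(C(=O)C(C)C)=C1O | intermediate
12 | 2-[3-benzyl-2-(1-hydroxy-2-methylprop-2-en-1-ylidene)-4-methyl-2,3-dihydro-1,3-thiazol-5-yl]ethan-1-ol (Breslow enaminol) | C=C(C)C(O)=C1SC(CCO)=C(C)N1Cc1ccccc1 | intermediate
13 | 1-{3-[(3-acetyl-2,4-dihydroxy-6-methoxy-5-methylphenyl)methyl]-2,4,6-trihydroxy-5-(2-methylpropanoyl)phenyl}-3-methylbut-3-en-2-one | C=C(C)C(=O)Cc1c(O)c(Cc2c(O)c(C(C)=O)c(O)c(C)c2OC)c(O)c(C(=O)C(C)C)c1O | intermediate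
14 | pentakis(O-trimethylsilyl) ether of 13 | C=C(C)C(=O)Cc1c(O[Si](C)(C)C)c(Cc2c(O[Si](C)(C)C)c(C(C)=O)c(O[Si](C)(C)C)c(C)c2OC)c(O[Si](C)(C)C)c(C(=O)C(C)C)c1O[Si](C)(C)C | intermediate
15 | pentakis(O-trimethylsilyl) ether of 16, (R)-carbinol | C=C(C)[C@H](O)Cc1c(O[Si](C)(C)C)c(Cc2c(O[Si](C)(C)C)c(C(C)=O)c(O[Si](C)(C)C)c(C)c2OC)c(O[Si](C)(C)C)c(C(=O)C(C)C)c1O[Si](C)(C)C | intermediate
16 | 1-{3-[(3-acetyl-2,4-dihydroxy-6-methoxy-5-methylphenyl)methyl]-2,4,6-trihydroxy-5-[(2R)-2-hydroxy-3-methylbut-3-en-1-yl]phenyl}-2-methylpropan-1-one | C=C(C)[C@H](O)Cc1c(O)c(Cc2c(O)c(C(C)=O)c(O)c(C)c2OC)c(O)c(C(=O)C(C)C)c1O | target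

**Totals**
Total step count: 5. Longest linear sequence: 4 steps (step 2 or step 1, then steps 3, 4 and 5).

**Steps most likely to fail, with fallbacks**

Step 4 (key bond). The risks are attack of the methacrolein-derived enaminol through its terminal carbon (homoenolate path, leading to ring-fused lactones or O-acylation), self-condensation of methacrolein, and trapping of the carbene by the quinone methide. The fallback sets out from 10 (made as in the first stage of step 4) and comes back at 13. Methacrolein 9 is first combined with dimethylamine to give the saturated aldehyde 3-(dimethylamino)-2-methylpropanal F1, which cannot form a homoenolate and is not a Michael acceptor. Its thiazolium-catalysed addition to quinone methide 11 gives the β-amino ketone 1-{3-[(3-acetyl-2,4-dihydroxy-6-methoxy-5-methylphenyl)methyl]-2,4,6-trihydroxy-5-(2-methylpropanoyl)phenyl}-4-(dimethylamino)-3-methylbutan-2-one F2. Warming F2 with acetic acid in toluene eliminates dimethylamine and delivers 13.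

Step 5. The risks are insufficient facial discrimination between the isopropenyl and the bulky arylmethyl group, and partial reduction of an aryl ketone. The fallback sets out from 13 and comes back at 16. Luche reduction (NaBH4, CeCl3·7H2O, MeOH, −40 °C) of unprotected 13 gives the racemic allylic alcohol 1-{3-[(3-acetyl-2,4-dihydroxy-6-methoxy-5-methylphenyl)methyl]-2,4,6-trihydroxy-5-(2-hydroxy-3-methylbut-3-en-1-yl)phenyl}-2-methylpropan-1-one F3. Lipase-catalysed acetylation (Amano PS, vinyl acetate, MTBE) should then convert the (S)-enantiomer into the (S)-acetate (2S)-1-{3-[(3-acetyl-2,4-dihydroxy-6-methoxy-5-methylphenyl)methyl]-2,4,6-trihydroxy-5-(2-methylpropanoyl)phenyl}-3-methylbut-3-en-2-yl acetate F4, by Kazlauskas' rule with arylmethyl as the large group. The unreacted (R)-alcohol is 16 and is separated by chromatography; the enantiopreference must be confirmed experimentally.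

Step 3. The risks are double bridging of 3 and base- or heat-induced scrambling of the methylene bridge. The fallback sets out from 3 and comes back at 10, so the first stage of step 4 is skipped. Compound 3 is treated with 2.2 equivalents of Eschenmoser's salt and Et3N to give the bis-Mannich base 1-{3,5-bis[(dimethylamino)methyl]-2,4,6-trihydroxyphenyl}-2-methylpropan-1-one F5, which has no free ring carbon. Heating F5 (3 equiv) with 5 in MeCN generates the mono-quinone methide 2-[(dimethylamino)methyl]-3,5-dihydroxy-6-methylidene-4-(2-methylpropanoyl)cyclohexa-2,4-dien-1-one F6. The single free ring carbon of 5 captures F6 and gives 10 directly, which is carried into the carbene-catalysed stage of step 4.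

**Further compounds**
F1 | step 4 | 3-(dimethylamino)-2-methylpropanal | CN(C)CC(C)C=O
F2 | step 4 | 1-{3-[(3-acetyl-2,4-dihydroxy-6-methoxy-5-methylphenyl)methyl]-2,4,6-trihydroxy-5-(2-methylpropanoyl)phenyl}-4-(dimethylamino)-3-methylbutan-2-one | CN(C)CC(C)C(=O)Cc1c(O)c(Cc2c(O)c(C(C)=O)c(O)c(C)c2OC)c(O)c(C(=O)C(C)C)c1O
F3 | step 5 | racemic 1-{3-[(3-acetyl-2,4-dihydroxy-6-methoxy-5-methylphenyl)methyl]-2,4,6-trihydroxy-5-(2-hydroxy-3-methylbut-3-en-1-yl)phenyl}-2-methylpropan-1-one | C=C(C)C(O)Cc1c(O)c(Cc2c(O)c(C(C)=O)c(O)c(C)c2OC)c(O)c(C(=O)C(C)C)c1O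
F4 | step 5 | (2S)-1-{3-[(3-acetyl-2,4-dihydroxy-6-methoxy-5-methylphenyl)methyl]-2,4,6-trihydroxy-5-(2-methylpropanoyl)phenyl}-3-methylbut-3-en-2-yl acetate | C=C(C)[C@@H](OC(C)=O)Cc1c(O)c(Cc2c(O)c(C(C)=O)c(O)c(C)c2OC)c(O)c(C(=O)C(C)C)c1O
F5 | step 3 | 1-{3,5-bis[(dimethylamino)methyl]-2,4,6-trihydroxyphenyl}-2-methylpropan-1-one | CC(C)C(=O)c1c(O)c(CN(C)C)c(O)c(CN(C)C)c1O
F6 | step 3 | 2-[(dimethylamino)methyl]-3,5-dihydroxy-6-methylidene-4-(2-methylpropanoyl)cyclohexa-2,4-dien-1-one | C=C1C(=O)C(CN(C)C)=C(O)C(C(=O)C(C)C)=C1O
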